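**Assumption:** carbons are numbered as in germacranolides (C1 ketone, C4=C5 olefin, C6 lactone oxygen, C8 methacrylate, C10 tertiary acetate, C12 lactone carbonyl, C13 acetoxymethyl); (R)-citramalic acid, both ProPhenol antipodes and the silyl propargyl ether are taken as catalogue items; the ligand antipode in step 9 is assigned by analogy with the ProPhenol alkynylation model and would be exchanged for its mirror image if the opposite carbinol formed.

## Retrosynthetic overview

1. The esters go on last: C8 methacrylate, then the C13 and C10 acetates together.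
2. Key disconnection C7–C8: an intramolecular Nozaki–Hiyama–Kishi closure of a fully substituted 4-iodobutenolide onto a β-hydroxy aldehyde forms the ten-membered ring and sets C8 by chromium chelation; no olefin metathesis is used.
3. The butenolide is built on the open chain from a propargylic alcohol by alkyne diiodination and carbonylative lactonisation; C6 comes from a ligand-controlled alkynylation of a Z-enal.
4. The Z-trisubstituted olefin comes from anti carbomagnesiation of propargyl alcohol, C2–C3 from an enolate allylation, and C10 from (R)-citramalic acid.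
5. Ring order: butenolide first, ten-membered carbocycle second.

## Route

Step 1
Reactants: 1 (R)-citramalic acid [(2R)-2-hydroxy-2-methylbutanedioic acid]
Product: 2 2-[(4R)-2,2,4-trimethyl-5-oxo-1,3-dioxolan-4-yl]acetic acid
Conditions: 2,2-dimethoxypropane, TsOH·H2O (cat.), rt
Reagents that add atoms: 2,2-dimethoxypropane, COC(C)(C)OC
Why: Acid-catalysed acetalisation ties the α-hydroxy acid into the favoured five-membered dioxolanone, which tells the two carboxyls apart and breaks no bond to the C10 centre (stays R).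

Step 2
Reactants: 2 2-[(4R)-2,2,4-trimethyl-5-oxo-1,3-dioxolan-4-yl]acetic acid
Product: 4 (3R)-3-hydroxy-3-methyloxolan-2-one, via hydroxyethyl dioxolanone 3 (not isolated)
Conditions: BH3·SMe2, THF, 0 °C to rt; MeOH; then TsOH·H2O (cat.), CH2Cl2, rt
Reagents that add atoms: none
Why: Borane reduces the free carboxylic acid chemoselectively (acyloxyborane pathway) beside the dioxolanone, and acid then drives translactonisation to the γ-lactone with loss of acetone.

Step 3
Reactants: 4 (3R)-3-hydroxy-3-methyloxolan-2-one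
Product: 5 (3R)-3,5-dihydroxy-3-methylpentan-2-one
Conditions: MeLi (2.2 equiv), THF, −78 °C; aq. NH4Cl
Reagents that add atoms: methyllithium, [Li]C
Why: Organolithium addition to a lactone stops at the ketone because the first equivalent makes the tertiary alkoxide and the second gives a lithium lactolate that only collapses on work-up.

Step 4
Reactants: 5 (3R)-3,5-dihydroxy-3-methylpentan-2-one
Product: 6 1-[(4R)-2,2,4-trimethyl-1,3-dioxan-4-yl]ethan-1-one
Conditions: 2,2-dimethoxypropane, PPTS (cat.), acetone, 4 Å sieves, rt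
Reagents that add atoms: 2,2-dimethoxypropane, COC(C)(C)OC
Why: Transacetalisation to the 1,3-diol acetonide masks both hydroxyls for the enolate chemistry and leaves a ketone that can enolise only towards its methyl group.

Step 5
Reactants: 7 prop-2-yn-1-ol
Product: 9 (2Z)-3-iodo-2-methylprop-2-en-1-ol, via alkenylmagnesium alkoxide 8 (not isolated)
Conditions: MeMgBr (2.5 equiv), CuI (10 mol%), THF, −10 °C to rt; then I2, −10 °C
Reagents that add atoms: methylmagnesium bromide, C[Mg]Br; iodine, [I][I]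
Why: Duboudin–Jousseaume carbomagnesiation: the magnesium alkoxide directs anti addition of Me–Mg so that magnesium ends cis to CH2O, and iodinolysis with retention fixes the Z geometry that becomes the C4=C5 olefin.

Step 6
Reactants: 9 (2Z)-3-iodo-2-methylprop-2-en-1-ol
Product: 10 (1Z)-3-bromo-1-iodo-2-methylprop-1-ene
Conditions: CBr4, PPh3, CH2Cl2, 0 °C
Reagents that add atoms: carbon tetrabromide, BrC(Br)(Br)Br
Why: Appel bromination replaces the primary allylic hydroxyl by SN2 without touching the olefin geometry or the vinyl iodide.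

Step 7
Reactants: 6 1-[(4R)-2,2,4-trimethyl-1,3-dioxan-4-yl]ethan-1-one; 10 (1Z)-3-bromo-1-iodo-2-methylprop-1-ene
Product: 12 (4Z)-5-iodo-4-methyl-1-[(4R)-2,2,4-trimethyl-1,3-dioxan-4-yl]pent-4-en-1-one, via lithium enolate 11 (not isolated)
Conditions: LiN(iPr)2 (1.05 equiv), THF, −78 °C; then 10, DMPU, −78 to −30 °C
Reagents that add atoms: none
Why: Kinetic enolate alkylation: the only enolisable side is the methyl group (C10 is quaternary) and the enolate displaces the allylic bromide by SN2, forming C2–C3 with the Z-vinyl iodide carried through unchanged.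

Step 8
Reactants: 12 (4Z)-5-iodo-4-methyl-1-[(4R)-2,2,4-trimethyl-1,3-dioxan-4-yl]pent-4-en-1-one
Product: 13 (2Z)-3-methyl-6-oxo-6-[(4R)-2,2,4-trimethyl-1,3-dioxan-4-yl]hex-2-enal
Conditions: Pd(PPh3)4 (5 mol%), CO (1 atm), Bu3SnH (slow addition), THF, 50 °C
Reagents that add atoms: carbon monoxide, [C-]#[O+]
Why: Stille reductive carbonylation (oxidative addition, CO insertion, hydride transfer from tin) turns the vinyl iodide into the enal with retention of the Z geometry.

Step 9
Reactants: 13 (2Z)-3-methyl-6-oxo-6-[(4R)-2,2,4-trimethyl-1,3-dioxan-4-yl]hex-2-enal; 14 tert-butyl(diphenyl)(prop-2-yn-1-yloxy)silane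
Product: 16 (4Z,6R)-9-{[tert-butyl(diphenyl)silyl]oxy}-6-hydroxy-4-methyl-1-[(4R)-2,2,4-trimethyl-1,3-dioxan-4-yl]non-4-en-7-yn-1-one, via alkynylzinc reagent 15 (not isolated)
Conditions: Me2Zn (3 equiv), (S,S)-ProPhenol (20 mol%), Ph3P=O (40 mol%), toluene, 0 °C; then 13, 4 °C
Reagents that add atoms: none
Why: Trost zinc–ProPhenol alkynylation: the chiral dinuclear zinc alkoxide binds the enal and delivers the alkynyl group to one face, creating the future C6 as R, while the alkylzinc species leave the ketone alone.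

Step 10
Reactants: 16 (4Z,6R)-9-{[tert-butyl(diphenyl)silyl]oxy}-6-hydroxy-4-methyl-1-[(4R)-2,2,4-trimethyl-1,3-dioxan-4-yl]non-4-en-7-yn-1-one
Product: 17 (4Z,6R,7E)-9-{[tert-butyl(diphenyl)silyl]oxy}-6-hydroxy-7,8-diiodo-4-methyl-1-[(4R)-2,2,4-trimethyl-1,3-dioxan-4-yl]nona-4,7-dien-1-one
Conditions: I2 (1.3 equiv), NaHCO3, CH2Cl2, dark, rt
Reagents that add atoms: iodine, [I][I]
Why: Anti addition of iodine to the alkyne gives the E-diiodide irreversibly, whereas addition to the trisubstituted olefin is reversible and stereoretentive in the dark, and the carbinol centre is not involved.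

Step 11
Reactants: 17 (4Z,6R,7E)-9-{[tert-butyl(diphenyl)silyl]oxy}-6-hydroxy-7,8-diiodo-4-methyl-1-[(4R)-2,2,4-trimethyl-1,3-dioxan-4-yl]nona-4,7-dien-1-one
Product: 18 (5R)-3-({[tert-butyl(diphenyl)silyl]oxy}methyl)-4-iodo-5-{(1Z)-2-methyl-5-oxo-5-[(4R)-2,2,4-trimethyl-1,3-dioxan-4-yl]pent-1-en-1-yl}furan-2(5H)-one
Conditions: PdCl2(PPh3)2 (5 mol%), K2CO3, CO (1 atm), THF, rt
Reagents that add atoms: carbon monoxide, [C-]#[O+]
Why: Stille–Cowell carbonylative lactonisation: only the C–I bond cis to the carbinol gives an acylpalladium that the hydroxyl can trap as a five-membered lactone, the silyl ether offers no β-leaving group, and the C6–O bond is never broken.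

Step 12
Reactants: 18 (5R)-3-({[tert-butyl(diphenyl)silyl]oxy}methyl)-4-iodo-5-{(1Z)-2-methyl-5-oxo-5-[(4R)-2,2,4-trimethyl-1,3-dioxan-4-yl]pent-1-en-1-yl}furan-2(5H)-one
Product: 19 (5R)-3-({[tert-butyl(diphenyl)silyl]oxy}methyl)-5-[(1Z,6R)-6,8-dihydroxy-2,6-dimethyl-5-oxooct-1-en-1-yl]-4-iodofuran-2(5H)-one
Conditions: AcOH/H2O/THF (3:1:1), 40 °C
Reagents that add atoms: none
Why: Mild acid hydrolysis of the acetonide frees the C8 and C10 hydroxyls, while the acid-stable silyl ether, the iodobutenolide and all stereocentres are untouched.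

Step 13
Reactants: 19 (5R)-3-({[tert-butyl(diphenyl)silyl]oxy}methyl)-5-[(1Z,6R)-6,8-dihydroxy-2,6-dimethyl-5-oxooct-1-en-1-yl]-4-iodofuran-2(5H)-one
Product: 20 (3R,7Z)-8-[(2R)-4-({[tert-butyl(diphenyl)silyl]oxy}methyl)-3-iodo-5-oxo-2,5-dihydrofuran-2-yl]-3-hydroxy-3,7-dimethyl-4-oxooct-7-enal
Conditions: Dess–Martin periodinane (1.2 equiv), NaHCO3, CH2Cl2, 0 °C
Reagents that add atoms: none
Why: Dess–Martin oxidation converts the only primary alcohol into the aldehyde, the tertiary C10 alcohol cannot be oxidised, and the buffered medium avoids β-elimination or retro-aldol of the β-hydroxy aldehyde.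

Step 14
Reactants: 20 (3R,7Z)-8-[(2R)-4-({[tert-butyl(diphenyl)silyl]oxy}methyl)-3-iodo-5-oxo-2,5-dihydrofuran-2-yl]-3-hydroxy-3,7-dimethyl-4-oxooct-7-enal
Product: 21 (6R,8S,10R)-13-[tert-butyl(diphenyl)silyl]oxy-8,10-dihydroxy-1-oxogermacra-4Z,7(11)-dien-12,6-olide
Conditions: CrCl2 (10 equiv), NiCl2 (2 mol%), DMSO/THF (3:1), 0.002 M, syringe-pump addition, rt
Reagents that add atoms: none
Why: Nozaki–Hiyama–Kishi macrocyclisation: zerovalent nickel inserts into the vinylogous acyl iodide, the alkenyl group passes to trivalent chromium and adds only to the aldehyde, and a chromium bridge between the C10 hydroxyl and the aldehyde oxygen can span the closing ring only with both C–O bonds on the same face, which is the 8S alcohol.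

Step 15
Reactants: 21 (6R,8S,10R)-13-[tert-butyl(diphenyl)silyl]oxy-8,10-dihydroxy-1-oxogermacra-4Z,7(11)-dien-12,6-olide
Product: 22 (6R,8S,10R)-13-[tert-butyl(diphenyl)silyl]oxy-10-hydroxy-8-methacryloyloxy-1-oxogermacra-4Z,7(11)-dien-12,6-olide
Conditions: methacrylic anhydride (1.5 equiv), DMAP (0.2 equiv), Et3N, CH2Cl2, 0 °C
Reagents that add atoms: methacrylic anhydride, C=C(C)C(=O)OC(=O)C(C)=C
Why: DMAP-catalysed acylation (Steglich type) esterifies the secondary C8 alcohol much faster than the tertiary C10 alcohol, with retention at C8 because its C–O bond is not broken.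

Step 16
Reactants: 22 (6R,8S,10R)-13-[tert-butyl(diphenyl)silyl]oxy-10-hydroxy-8-methacryloyloxy-1-oxogermacra-4Z,7(11)-dien-12,6-olide
Product: 23 (6R,8S,10R)-10,13-dihydroxy-8-methacryloyloxy-1-oxogermacra-4Z,7(11)-dien-12,6-olide
Conditions: HF·pyridine, pyridine/THF, 0 °C to rt
Reagents that add atoms: none
Why: Fluoride-driven Si–O cleavage releases the C13 alcohol under buffered conditions that the lactone, the methacrylate and the C6 hydrogen tolerate.

Step 17
Reactants: 23 (6R,8S,10R)-10,13-dihydroxy-8-methacryloyloxy-1-oxogermacra-4Z,7(11)-dien-12,6-olide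
Product: 24 (6R,8S,10R)-10,13-diacetoxy-8-methacryloyloxy-1-oxogermacra-4Z,7(11)-dien-12,6-olide (CNP0115165.2)
Conditions: Ac2O (10 equiv), DMAP (3 equiv), CH2Cl2, rt to 35 °C
Reagents that add atoms: acetic anhydride, CC(=O)OC(C)=O
Why: DMAP-catalysed acetylation through the N-acetylpyridinium ion is strong enough for the tertiary α-ketol as well as the primary alcohol, so both acetates go on in one operation without touching a stereocentre.

## Compound list

1 | (R)-citramalic acid [(2R)-2-hydroxy-2-methylbutanedioic acid] | C[C@@](O)(CC(=O)O)C(=O)O | starting material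
2 | 2-[(4R)-2,2,4-trimethyl-5-oxo-1,3-dioxolan-4-yl]acetic acid | C[C@]1(CC(=O)O)OC(C)(C)OC1=O | intermediate
3 | (5R)-5-(2-hydroxyethyl)-2,2,5-trimethyl-1,3-dioxolan-4-one | C[C@]1(CCO)OC(C)(C)OC1=O | intermediate
4 | (3R)-3-hydroxy-3-methyloxolan-2-one | C[C@@]1(O)CCOC1=O | intermediate
5 | (3R)-3,5-dihydroxy-3-methylpentan-2-one | C[C@@](O)(CCO)C(C)=O | intermediate
6 | 1-[(4R)-2,2,4-trimethyl-1,3-dioxan-4-yl]ethan-1-one | C[C@]1(OC(C)(C)OCC1)C(C)=O | intermediate
7 | prop-2-yn-1-ol | C#CCO | starting material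
8 | bromomagnesium (2Z)-3-(bromomagnesio)-2-methylprop-2-en-1-olate | Br[Mg]OC/C(C)=C\[Mg]Br | intermediate
9 | (2Z)-3-iodo-2-methylprop-2-en-1-ol | OC/C(C)=C\I | intermediate
10 | (1Z)-3-bromo-1-iodo-2-methylprop-1-ene | BrC/C(C)=C\I | intermediate
11 | lithium 1-[(4R)-2,2,4-trimethyl-1,3-dioxan-4-yl]ethen-1-olate | C[C@]1(OC(C)(C)OCC1)C(=C)O[Li] | intermediate
12 | (4Z)-5-iodo-4-methyl-1-[(4R)-2,2,4-trimethyl-1,3-dioxan-4-yl]pent-4-en-1-one | C[C@]1(OC(C)(C)OCC1)C(=O)CC/C(C)=C\I | intermediate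
13 | (2Z)-3-methyl-6-oxo-6-[(4R)-2,2,4-trimethyl-1,3-dioxan-4-yl]hex-2-enal | C[C@]1(OC(C)(C)OCC1)C(=O)CC/C(C)=C\C=O | intermediate
14 | tert-butyl(diphenyl)(prop-2-yn-1-yloxy)silane | C#CCO[Si](c1ccccc1)(c1ccccc1)C(C)(C)C | starting material
15 | methyl{3-[tert-butyl(diphenyl)silyl]oxyprop-1-yn-1-yl}zinc | C[Zn]C#CCO[Si](c1ccccc1)(c1ccccc1)C(C)(C)C | intermediate
16 | (4Z,6R)-9-{[tert-butyl(diphenyl)silyl]oxy}-6-hydroxy-4-methyl-1-[(4R)-2,2,4-trimethyl-1,3-dioxan-4-yl]non-4-en-7-yn-1-one | C[C@]1(OC(C)(C)OCC1)C(=O)CC/C(C)=C\[C@@H](O)C#CCO[Si](c1ccccc1)(c1ccccc1)C(C)(C)C | intermediate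
17 | (4Z,6R,7E)-9-{[tert-butyl(diphenyl)silyl]oxy}-6-hydroxy-7,8-diiodo-4-methyl-1-[(4R)-2,2,4-trimethyl-1,3-dioxan-4-yl]nona-4,7-dien-1-one | C[C@]1(OC(C)(C)OCC1)C(=O)CC/C(C)=C\[C@@H](O)/C(I)=C(\I)CO[Si](c1ccccc1)(c1ccccc1)C(C)(C)C | intermediate
18 | (5R)-3-({[tert-butyl(diphenyl)silyl]oxy}methyl)-4-iodo-5-{(1Z)-2-methyl-5-oxo-5-[(4R)-2,2,4-trimethyl-1,3-dioxan-4-yl]pent-1-en-1-yl}furan-2(5H)-one | C[C@]1(OC(C)(C)OCC1)C(=O)CC/C(C)=C\[C@H]2OC(=O)C(CO[Si](c3ccccc3)(c3ccccc3)C(C)(C)C)=C2I | intermediate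
19 | (5R)-3-({[tert-butyl(diphenyl)silyl]oxy}methyl)-5-[(1Z,6R)-6,8-dihydroxy-2,6-dimethyl-5-oxooct-1-en-1-yl]-4-iodofuran-2(5H)-one | C[C@@](O)(CCO)C(=O)CC/C(C)=C\[C@H]1OC(=O)C(CO[Si](c2ccccc2)(c2ccccc2)C(C)(C)C)=C1I | intermediate
20 | (3R,7Z)-8-[(2R)-4-({[tert-butyl(diphenyl)silyl]oxy}methyl)-3-iodo-5-oxo-2,5-dihydrofuran-2-yl]-3-hydroxy-3,7-dimethyl-4-oxooct-7-enal | C[C@@](O)(CC=O)C(=O)CC/C(C)=C\[C@H]1OC(=O)C(CO[Si](c2ccccc2)(c2ccccc2)C(C)(C)C)=C1I | intermediate
21 | (6R,8S,10R)-13-[tert-butyl(diphenyl)silyl]oxy-8,10-dihydroxy-1-oxogermacra-4Z,7(11)-dien-12,6-olide | O[C@H]1C[C@@](C)(O)C(=O)CC/C(C)=C\[C@H]2OC(=O)C(CO[Si](c3ccccc3)(c3ccccc3)C(C)(C)C)=C12 | intermediate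
22 | (6R,8S,10R)-13-[tert-butyl(diphenyl)silyl]oxy-10-hydroxy-8-methacryloyloxy-1-oxogermacra-4Z,7(11)-dien-12,6-olide | C=C(C)C(=O)O[C@H]1C[C@@](C)(O)C(=O)CC/C(C)=C\[C@H]2OC(=O)C(CO[Si](c3ccccc3)(c3ccccc3)C(C)(C)C)=C12 | intermediate
23 | (6R,8S,10R)-10,13-dihydroxy-8-methacryloyloxy-1-oxogermacra-4Z,7(11)-dien-12,6-olide | C=C(C)C(=O)O[C@H]1C[C@@](C)(O)C(=O)CC/C(C)=C\[C@H]2OC(=O)C(CO)=C12 | intermediate
24 | (6R,8S,10R)-10,13-diacetoxy-8-methacryloyloxy-1-oxogermacra-4Z,7(11)-dien-12,6-olide (CNP0115165.2) | C=C(C)C(=O)O[C@H]1C[C@@](C)(OC(C)=O)C(=O)CC/C(C)=C\[C@H]2OC(=O)C(COC(C)=O)=C12 | target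

## Step count and risk

Total step count: 17. Longest linear sequence: 15 (steps 1–4 and 7–17; steps 5 and 6 are the side branch).

The three steps most likely to fail are 9, 10 and 14.

Step 9 asks a catalytic alkynylation to work on a Z-enal that also carries a ketone, and the sense and level of induction are not assured. The fallback sets out from 13. The alkyne 14 is added without a chiral ligand (Zn(OTf)2, Et3N, toluene) to give the C6-epimeric alcohol mixture F1. MnO2 oxidises this doubly activated carbinol to the ynone F2. Reduction with (R)-2-methyl-CBS-oxazaborolidine and catecholborane at −78 °C, with the Z-alkenyl side acting as the large group, then sets the centre by reagent control and comes back to the route at 16.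

Step 10 exposes a doubly activated propargylic alcohol and a Z olefin to iodine, and step 11 then has to tell two vinyl iodides apart. The fallback sets out from 16 and builds the ring in one operation by chloropalladation–carbonylation (PdCl2 5 mol%, CuCl2 3 equiv, CO 1 atm, THF, rt), giving the 4-chlorobutenolide F3. Chloride is then exchanged for iodide by addition–elimination (NaI, acetone, 50 °C), which comes back to the route at 18.

Step 14 may close the ring without the chelate controlling C8. The fallback sets out from 20. If the same ring closure gives mainly the 8R alcohol F4, the ester is introduced with inversion instead of retention: Mitsunobu esterification of F4 with methacrylic acid (PPh3, DIAD, toluene, 0 °C) comes back to the route at 22.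

## Further compounds

F1 | step 9 | (4Z)-9-{[tert-butyl(diphenyl)silyl]oxy}-6-hydroxy-4-methyl-1-[(4R)-2,2,4-trimethyl-1,3-dioxan-4-yl]non-4-en-7-yn-1-one as the mixture of C6 epimers | C[C@]1(OC(C)(C)OCC1)C(=O)CC/C(C)=C\C(O)C#CCO[Si](c1ccccc1)(c1ccccc1)C(C)(C)C
F2 | step 9 | (4Z)-9-{[tert-butyl(diphenyl)silyl]oxy}-4-methyl-1-[(4R)-2,2,4-trimethyl-1,3-dioxan-4-yl]non-4-en-7-yne-1,6-dione | C[C@]1(OC(C)(C)OCC1)C(=O)CC/C(C)=C\C(=O)C#CCO[Si](c1ccccc1)(c1ccccc1)C(C)(C)C
F3 | step 10 | (5R)-3-({[tert-butyl(diphenyl)silyl]oxy}methyl)-4-chloro-5-{(1Z)-2-methyl-5-oxo-5-[(4R)-2,2,4-trimethyl-1,3-dioxan-4-yl]pent-1-en-1-yl}furan-2(5H)-one | C[C@]1(OC(C)(C)OCC1)C(=O)CC/C(C)=C\[C@H]2OC(=O)C(CO[Si](c3ccccc3)(c3ccccc3)C(C)(C)C)=C2Cl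
F4 | step 14 | (6R,8R,10R)-13-[tert-butyl(diphenyl)silyl]oxy-8,10-dihydroxy-1-oxogermacra-4Z,7(11)-dien-12,6-olide | O[C@@H]1C[C@@](C)(O)C(=O)CC/C(C)=C\[C@H]2OC(=O)C(CO[Si](c3ccccc3)(c3ccccc3)C(C)(C)C)=C12
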